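**Plan**
1. Retrosynthesis: first the 7-OH is masked as a MOM acetal; then the O–CMe2 bond of the B-ring 2,2-dimethyl-2H-pyran is cut. This ring (O on C4', CMe2, CH=CH on C3', fused across C3'–C4') is a C3' prenyl group folded back onto the 4'-phenol oxygen at a higher oxidation level, so it can be made from an ortho-prenylphenol by dehydrogenation.
2. Both prenyl groups (on C6 and C3') are then cut at their CH=CMe2 double bonds (cross-metathesis) to C-allyl groups. The aryl–CH2 bonds at C6 and C3' are traced back by [3,3] shifts to the 5-O- and 4'-O-allyl ethers of 7-O-MOM genistein.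
3. Forward: genistein supplies the chromone and both benzene rings intact. O7 is capped, O5 and O4' are allylated, a double Claisen rearrangement moves the allyl groups to C6 and C3', and metathesis turns them into prenyl groups. The only new ring, the pyran, closes in step 5, and mild acid then frees the 7-OH.
4. Stereochemistry: the target has no stereocentre, so nothing has to be set; only the double-bond geometry of the transient oxatriene matters for ring closure.

Key step: step 5

Remark: isochandalone has no stereogenic centre and no configurationally defined double bond, so "single enantiomer" reduces to the constitution of a single achiral compound.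

**Step 1**
Reactants: 1 genistein; 2 chloromethyl methyl ether
Product: 3 7-O-MOM genistein (5-hydroxy-3-(4-hydroxyphenyl)-7-(methoxymethoxy)chromen-4-one)
Conditions: MOMCl (1.05 equiv), K2CO3 (1.1 equiv), acetone, 0 °C → rt
Reagents that add atoms: chloromethyl methyl ether, COCCl
Why: The 7-OH is the most acidic phenol of genistein (vinylogous acid through the pyrone, not hydrogen-bonded), so one equivalent of carbonate and MOMCl should give a regioselective Williamson-type O-alkylation at O7 while the chelated 5-OH and the less acidic 4'-OH stay free.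

**Step 2**
Reactants: 3 7-O-MOM genistein; 4 allyl bromide
Product: 5 5,4'-di-O-allyl-7-O-MOM genistein (5-allyloxy-3-(4-allyloxyphenyl)-7-(methoxymethoxy)chromen-4-one)
Conditions: allyl bromide (4 equiv), K2CO3 (4 equiv), DMF, 60 °C
Reagents that add atoms: allyl bromide, C=CCBr
Why: Exhaustive Williamson O-allylation, in which the 4'-phenoxide reacts readily and excess allyl bromide with carbonate in warm DMF should also alkylate the hydrogen-bonded 5-OH, the usual way to prepare 5-allyloxychromones for Claisen chemistry.

**Step 3**
Reactants: 5 5,4'-di-O-allyl-7-O-MOM genistein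
Product: 6 6,3'-diallyl-7-O-MOM genistein (6-allyl-3-(3-allyl-4-hydroxyphenyl)-5-hydroxy-7-(methoxymethoxy)chromen-4-one)
Conditions: PhNEt2, 200 °C, sealed tube, Ar
Reagents that add atoms: none
Why: Double aromatic Claisen rearrangement ([3,3]-sigmatropic shift, then tautomerisation), in which the 5-O-allyl group can only migrate to C6, its single free ortho position, and the 4'-O-allyl group to the equivalent C3'/C5' positions, while the basic amine solvent speeds rearomatisation ahead of Cope migration to C8 and suppresses acid-type cyclisation of the new o-allylphenols.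

**Step 4**
Reactants: 6 6,3'-diallyl-7-O-MOM genistein; 7 2-methylbut-2-ene
Product: 8 7-O-MOM lupalbigenin (5-hydroxy-3-[4-hydroxy-3-(3-methylbut-2-enyl)phenyl]-7-(methoxymethoxy)-6-(3-methylbut-2-enyl)chromen-4-one)
Conditions: Grubbs II (10 mol %), 2-methylbut-2-ene (large excess), CH2Cl2, 40 °C, sealed tube
Reagents that add atoms: 2-methylbut-2-ene, CC=C(C)C
Why: Olefin cross-metathesis of terminal allylarenes with 2-methylbut-2-ene is the standard conversion of C-allyl into C-prenyl groups on free phenols and flavonoids; the excess trisubstituted partner should drive both sites to the prenyl stage with loss of propene, and the pyrone C2=C3 bond is inert.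

**Step 5**
Reactants: 8 7-O-MOM lupalbigenin
Product: 10 7-O-MOM isochandalone, via B-ring ortho-quinone methide 9 (not isolated)
Conditions: DDQ (1.05 equiv), PhMe, rt → 60 °C
Reagents that add atoms: none
Why: DDQ, pre-associated with the electron-rich 4'-hydroxyaryl ring as a charge-transfer complex, should abstract hydride from the 3'-CH2, which is benzylic, allylic and ortho to the free phenol, and transfer of the O4' proton to the reduced quinone gives the ortho-quinone methide 9, a 1-oxatriene (O=C4'–C3'=CH–CH=CMe2). Its Z isomer closes by thermal disrotatory oxa-6π electrocyclisation, formally a 6-endo union of O4' with the CMe2 terminus, which forms the O–CMe2 bond and the pyran ring and restores B-ring aromaticity; the E isomer would have to isomerise before it can close. The closest known reaction type is the DDQ cyclodehydrogenation of ortho-prenylphenols to 2,2-dimethyl-2H-chromenes, long used on prenylated flavonoids. No stereocentre arises, because the new sp3 carbon carries two methyl groups. The step needs chemoselectivity between the two prenyl groups: on ring A the O7 is capped as the MOM ether, so no quinone methide can form through it, and the 5-OH is held in a hydrogen bond to C4=O on a ring deactivated by that carbonyl, so with barely more than one equivalent of DDQ at moderate temperature the free, unchelated 4'-phenol side should react first.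

**Step 6**
Reactants: 10 7-O-MOM isochandalone
Product: 11 isochandalone
Conditions: HCl (1.25 M in MeOH), 40 °C
Reagents that add atoms: none
Why: Acid-catalysed acetal exchange (methanolysis) of the aryl MOM ether, helped by the good leaving-group ability of the 7-phenol; dilute methanolic HCl at moderate temperature is the usual way to unmask MOM-protected prenylated flavonoids without hydroalkoxylation of the prenyl group or addition to the chromene.

**Compound list**
1 | genistein (5,7-dihydroxy-3-(4-hydroxyphenyl)chromen-4-one) | O=c1c(-c2ccc(O)cc2)coc2cc(O)cc(O)c12 | starting material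
2 | chloromethyl methyl ether (MOMCl) | COCCl | starting material
3 | 7-O-MOM genistein (5-hydroxy-3-(4-hydroxyphenyl)-7-(methoxymethoxy)chromen-4-one) | O=c1c(-c2ccc(O)cc2)coc2cc(OCOC)cc(O)c12 | intermediate
4 | allyl bromide (3-bromoprop-1-ene) | C=CCBr | starting material
5 | 5,4'-di-O-allyl-7-O-MOM genistein (5-allyloxy-3-(4-allyloxyphenyl)-7-(methoxymethoxy)chromen-4-one) | O=c1c(-c2ccc(OCC=C)cc2)coc2cc(OCOC)cc(OCC=C)c12 | intermediate
6 | 6,3'-diallyl-7-O-MOM genistein (6-allyl-3-(3-allyl-4-hydroxyphenyl)-5-hydroxy-7-(methoxymethoxy)chromen-4-one) | C=CCc1c(OCOC)cc2occ(-c3ccc(O)c(CC=C)c3)c(=O)c2c1O | intermediate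
7 | 2-methylbut-2-ene | CC=C(C)C | starting material
8 | 7-O-MOM lupalbigenin (5-hydroxy-3-[4-hydroxy-3-(3-methylbut-2-enyl)phenyl]-7-(methoxymethoxy)-6-(3-methylbut-2-enyl)chromen-4-one) | CC(C)=CCc1c(OCOC)cc2occ(-c3ccc(O)c(CC=C(C)C)c3)c(=O)c2c1O | intermediate
9 | B-ring ortho-quinone methide (5-hydroxy-7-(methoxymethoxy)-6-(3-methylbut-2-enyl)-3-[(3Z)-3-(3-methylbut-2-enylidene)-4-oxocyclohexa-1,5-dienyl]chromen-4-one) | CC(C)=CCc1c(OCOC)cc2occ(C3=C/C(=C/C=C(C)C)C(=O)C=C3)c(=O)c2c1O | intermediate
10 | 7-O-MOM isochandalone (3-(2,2-dimethyl-2H-chromen-6-yl)-5-hydroxy-7-(methoxymethoxy)-6-(3-methylbut-2-enyl)chromen-4-one) | CC(C)=CCc1c(OCOC)cc2occ(-c3ccc4c(c3)C=CC(C)(C)O4)c(=O)c2c1O | intermediate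
11 | isochandalone (3-(2,2-dimethyl-2H-chromen-6-yl)-5,7-dihydroxy-6-(3-methylbut-2-enyl)chromen-4-one) | CC(C)=CCc1c(O)cc2occ(-c3ccc4c(c3)C=CC(C)(C)O4)c(=O)c2c1O | target

**Step count**
Total steps: 6. Longest linear sequence: 6 steps, from genistein 1 to isochandalone 11.

**Steps most likely to fail**

Step 5 (key step). What may go wrong: hydride abstraction also at the C6 prenyl CH2 with closure onto the chelated 5-OH, further dehydrogenation of the chromene once formed, or capture of the quinone methide by the hydroquinone instead of electrocyclisation. Fallback: the same oxatriene is generated without an oxidant by the aryl propargyl ether rearrangement. It sets out from 3. Alkylation of the free 4'-OH with 3-chloro-3-methylbut-1-yne (DBU, cat. CuCl2, MeCN, 0 °C) should give 4'-O-(2-methylbut-3-yn-2-yl)-7-O-MOM genistein F1, the hydrogen-bonded 5-OH staying free. Allyl bromide and K2CO3 in DMF then give 5-O-allyl-4'-O-(2-methylbut-3-yn-2-yl)-7-O-MOM genistein F2. Heating in N,N-diethylaniline at about 190 °C should bring about both the propargyl Claisen/[1,5]-H shift/oxa-6π cascade on ring B and the allyl Claisen shift to C6, giving 6-allyl-3-(2,2-dimethyl-2H-chromen-6-yl)-5-hydroxy-7-(methoxymethoxy)chromen-4-one F3. Cross-metathesis of the remaining allyl group with 7 under the conditions of step 4 comes back to the route at 10.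

Step 3. What may go wrong: incomplete rearrangement of the less activated B-ring ether, onward Cope migration of the C6 allyl group to C8 before tautomerisation, thermal erosion of the MOM acetal, or ring closure of the o-allylphenols to 2-methyl-2,3-dihydrobenzofurans at 200 °C. Fallback: the two aryl–carbon bonds are made at or below about 110 °C from two different ethers. It sets out from 3. Pd(PPh3)4-catalysed Tsuji–Trost O-allylation with tert-butyl 2-methylbut-3-en-2-yl carbonate (THF, 0 °C) should reverse-prenylate only the unchelated 4'-OH and give 4'-O-(2-methylbut-3-en-2-yl)-7-O-MOM genistein F4. Allyl bromide and K2CO3 in DMF then give 5-O-allyl-4'-O-(2-methylbut-3-en-2-yl)-7-O-MOM genistein F5. With Eu(fod)3 (10 mol %) in chlorobenzene at 100–110 °C the tertiary ether should rearrange thermally and deliver the 3'-prenyl group directly, while the chelating 5-allyloxy-4-one undergoes the Eu(III)-catalysed Claisen shift to C6, giving 6-allyl-3'-prenyl-7-O-MOM genistein F6. Cross-metathesis of its single allyl group with 7 comes back to the route at 8.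

Step 6. What may go wrong: acid-promoted hydroalkoxylation of the C6 prenyl double bond by the flanking 5- or 7-OH (closure to a dimethylchroman), and addition of methanol to the chromene or its oligomerisation while the acetal is cleaved. Fallback: O7 is carried through the whole sequence as a fluoride-labile SEM acetal, so no acid is needed at the end. It sets out from 1. 2-(Trimethylsilyl)ethoxymethyl chloride and K2CO3 in acetone should give 7-O-SEM genistein F7. The conditions of steps 2 to 5 then give in turn 5,4'-di-O-allyl-7-O-SEM genistein F8, 6,3'-diallyl-7-O-SEM genistein F9, 7-O-SEM lupalbigenin F10 and 7-O-SEM isochandalone F11. TBAF in THF/DMPU at 50 °C cleaves the SEM group by attack at silicon and comes back to the route at 11.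

**Further compounds**
F1 | step 5 | 4'-O-(2-methylbut-3-yn-2-yl)-7-O-MOM genistein | O=c1c(-c2ccc(OC(C)(C)C#C)cc2)coc2cc(OCOC)cc(O)c12
F2 | step 5 | 5-O-allyl-4'-O-(2-methylbut-3-yn-2-yl)-7-O-MOM genistein | O=c1c(-c2ccc(OC(C)(C)C#C)cc2)coc2cc(OCOC)cc(OCC=C)c12
F3 | step 5 | 6-allyl-3-(2,2-dimethyl-2H-chromen-6-yl)-5-hydroxy-7-(methoxymethoxy)chromen-4-one | C=CCc1c(OCOC)cc2occ(-c3ccc4c(c3)C=CC(C)(C)O4)c(=O)c2c1O
F4 | step 3 | 4'-O-(2-methylbut-3-en-2-yl)-7-O-MOM genistein | O=c1c(-c2ccc(OC(C)(C)C=C)cc2)coc2cc(OCOC)cc(O)c12
F5 | step 3 | 5-O-allyl-4'-O-(2-methylbut-3-en-2-yl)-7-O-MOM genistein | O=c1c(-c2ccc(OC(C)(C)C=C)cc2)coc2cc(OCOC)cc(OCC=C)c12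
F6 | step 3 | 6-allyl-3'-prenyl-7-O-MOM genistein (6-allyl-5-hydroxy-3-[4-hydroxy-3-(3-methylbut-2-enyl)phenyl]-7-(methoxymethoxy)chromen-4-one) | C=CCc1c(OCOC)cc2occ(-c3ccc(O)c(CC=C(C)C)c3)c(=O)c2c1O
F7 | step 6 | 7-O-SEM genistein | O=c1c(-c2ccc(O)cc2)coc2cc(OCOCC[Si](C)(C)C)cc(O)c12
F8 | step 6 | 5,4'-di-O-allyl-7-O-SEM genistein | O=c1c(-c2ccc(OCC=C)cc2)coc2cc(OCOCC[Si](C)(C)C)cc(OCC=C)c12
F9 | step 6 | 6,3'-diallyl-7-O-SEM genistein | C=CCc1c(OCOCC[Si](C)(C)C)cc2occ(-c3ccc(O)c(CC=C)c3)c(=O)c2c1O
F10 | step 6 | 7-O-SEM lupalbigenin | CC(C)=CCc1c(OCOCC[Si](C)(C)C)cc2occ(-c3ccc(O)c(CC=C(C)C)c3)c(=O)c2c1O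
F11 | step 6 | 7-O-SEM isochandalone | CC(C)=CCc1c(OCOCC[Si](C)(C)C)cc2occ(-c3ccc4c(c3)C=CC(C)(C)O4)c(=O)c2c1O
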